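**Strategy**

Everything rests on tracing both C–O bonds of the cyclohexane ring, at the tertiary carbon bonded to pyridone C5 and at the secondary carbon 1,4 to it, back to one molecule of oxygen. Singlet oxygen adds across a ring-locked 1,3-diene in a [4+2] cycloaddition; the resulting O–O bridge of a 2,3-dioxabicyclo[2.2.2]octene can only span one face, so alkene saturation and O–O cleavage leave the cis-1,4-diol. The precursor is 5-(cyclohexa-1,3-dien-1-yl)-2,4-dimethoxypyridine, in which the dimethoxypyridine masks the 1,4-dihydroxy-2-pyridone. The (R)-configured trienoyl chain is attached late at C3 by lithiation and addition to an organocatalytically made trienal.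

Key step: step 4

Assumption: the cycloadduct of the key step is racemic (one enantiomer is drawn) and becomes achiral once its alkene is saturated; the carbinol formed in the coupling step is an epimeric mixture that converges on oxidation. TES = triethylsilyl, TBS = tert-butyldimethylsilyl, SEM = 2-(trimethylsilyl)ethoxymethyl.

**Route**

Step 1
Reactants: 1 5-bromo-2,4-dimethoxypyridine; 2 3-ethoxycyclohex-2-en-1-one
Product: 5 3-(4,6-dimethoxypyridin-3-yl)cyclohex-2-en-1-one, via (4,6-dimethoxypyridin-3-yl)lithium 3 (not isolated), via lithium alkoxide of the 1,2-adduct 4 (not isolated)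
Conditions: n-BuLi, THF, −78 °C; then 2, −78 → 0 °C; then 2 M HCl, rt
Reagents that add atoms: water (from the aqueous acid, supplies the new carbonyl oxygen), O
Why: Bromine–lithium exchange gives the pyridyllithium, which adds 1,2 to the vinylogous ester, and acid hydrolysis with allylic transposition (Stork–Danheiser sequence) should give the 3-aryl enone; no stereocentre remains.

Step 2
Reactants: 5 3-(4,6-dimethoxypyridin-3-yl)cyclohex-2-en-1-one
Product: 7 5-(4,6-dimethoxypyridin-3-yl)cyclohexa-1,5-dien-1-yl trifluoromethanesulfonate, via lithium cross-conjugated dienolate 6 (not isolated)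
Conditions: LiN(iPr)2, THF, −78 °C; then PhNTf2, −78 → 0 °C; aq. NH4Cl
Reagents that add atoms: N-phenylbis(trifluoromethanesulfonimide), O=S(=O)(N(c1ccccc1)S(=O)(=O)C(F)(F)F)C(F)(F)F
Why: Kinetic deprotonation by the bulky amide at the α′-methylene gives the cross-conjugated dienolate, and O-sulfonylation (enol triflate formation) fixes the second ring double bond regiospecifically, which an acid-mediated dehydration of the allylic alcohol could not guarantee.

Step 3
Reactants: 7 5-(4,6-dimethoxypyridin-3-yl)cyclohexa-1,5-dien-1-yl trifluoromethanesulfonate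
Product: 8 5-(cyclohexa-1,3-dien-1-yl)-2,4-dimethoxypyridine
Conditions: Pd(OAc)2 (5 mol%), PPh3, HCO2H, Bu3N, DMF, 60 °C
Reagents that add atoms: none
Why: Palladium-catalysed formate reduction of the enol triflate (oxidative addition of zerovalent palladium, formate-to-hydride exchange with loss of CO2, reductive elimination) replaces OTf by H without moving the double bonds, so the aryl group sits at a terminus of the ring diene.

Step 4
Reactants: 8 5-(cyclohexa-1,3-dien-1-yl)-2,4-dimethoxypyridine
Product: 9 rac-5-(2,3-dioxabicyclo[2.2.2]oct-5-en-1-yl)-2,4-dimethoxypyridine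
Conditions: O2, tetraphenylporphyrin (1 mol%), white LED, CH2Cl2, −20 °C
Reagents that add atoms: dioxygen, O=O
Why: Tetraphenylporphyrin, excited by visible light, transfers energy to O2, and the singlet oxygen formed adds as a 2π dienophile across C1 and C4 of the ring diene in a concerted suprafacial [4+2] cycloaddition that makes both C–O bonds at once. The closest known reaction type is the photooxygenation of 1-arylcyclohexa-1,3-dienes and of α-terpinene to bicyclic endoperoxides. The one new ring, the six-membered 1,2-dioxine bridging the carbocycle, closes in this intermolecular cycloaddition itself and gives the 2,3-dioxabicyclo[2.2.2]octene. The two new stereocentres are the bridgeheads, and their relative configuration is dictated by the O–O tether, which can only span one face of the ring; the diene is achiral, so 9 is racemic, and no facial control is needed because the chirality vanishes once the alkene is saturated. The selectivity required is [4+2] addition over the ene reaction and over dehydrogenation to the biaryl, which the cisoid, ring-locked, aryl-conjugated diene and the low temperature should secure, while the 2,4-dimethoxypyridine is not attacked by singlet oxygen.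

Step 5
Reactants: 9 rac-5-(2,3-dioxabicyclo[2.2.2]oct-5-en-1-yl)-2,4-dimethoxypyridine
Product: 11 cis-1-(4,6-dimethoxypyridin-3-yl)cyclohexane-1,4-diol, via saturated endoperoxide 10 (not isolated)
Conditions: KO2CN=NCO2K, AcOH, MeOH/CH2Cl2, 0 °C → rt; then Zn, AcOH, rt
Reagents that add atoms: none
Why: Diimide reduction saturates the strained C=C without touching the O–O bond, and zinc in acetic acid then cleaves only the O–O bond by electron transfer (reductive peroxide cleavage), so both carbinol carbons keep the configuration fixed by the bridge and the achiral cis-1,4-diol should result.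

Step 6
Reactants: 11 cis-1-(4,6-dimethoxypyridin-3-yl)cyclohexane-1,4-diol
Product: 12 5-[cis-1,4-bis(triethylsilyloxy)cyclohexyl]-2,4-dimethoxypyridine
Conditions: Et3SiOTf, 2,6-lutidine, CH2Cl2, −78 → 0 °C
Reagents that add atoms: triethylsilyl trifluoromethanesulfonate, CC[Si](CC)(CC)OS(=O)(=O)C(F)(F)F
Why: The silyl triflate with a hindered pyridine base silylates both the secondary and the hindered tertiary hydroxyl (silyl ether formation), giving groups that fluoride removes together at the end.

Step 7
Reactants: 12 5-[cis-1,4-bis(triethylsilyloxy)cyclohexyl]-2,4-dimethoxypyridine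
Product: 13 5-[cis-1,4-bis(triethylsilyloxy)cyclohexyl]-2,4-dimethoxypyridine 1-oxide
Conditions: mCPBA, CH2Cl2, 0 °C → rt
Reagents that add atoms: 3-chloroperoxybenzoic acid, O=C(OO)c1cccc(Cl)c1
Why: The pyridine nitrogen, made nucleophilic by the 4-methoxy group, is oxidised by the peracid (N-oxidation), while the silyl ethers and the saturated ring are inert.

Step 8
Reactants: 13 5-[cis-1,4-bis(triethylsilyloxy)cyclohexyl]-2,4-dimethoxypyridine 1-oxide
Product: 15 5-[cis-1,4-bis(triethylsilyloxy)cyclohexyl]-1-hydroxy-4-methoxypyridin-2(1H)-one, via 1-acetoxy-2-pyridone 14 (not isolated)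
Conditions: AcCl, ClCH2CH2Cl, 50 °C; evaporate; then MeOH, Et3N, 0 °C → rt
Reagents that add atoms: none
Why: O-Acylation of the 2-alkoxypyridine N-oxide gives an N-acetoxypyridinium chloride whose activated 2-O-methyl group is removed by chloride (SN2 dealkylation) to the 1-acetoxy-2-pyridone, and base-buffered methanolysis of this active ester frees the N-hydroxy group; the 2-methyl should go in preference to the 4-methyl because the counter-ion sits next to the onium nitrogen and the 2-pyridone is the more stable product.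

Step 9
Reactants: 15 5-[cis-1,4-bis(triethylsilyloxy)cyclohexyl]-1-hydroxy-4-methoxypyridin-2(1H)-one
Product: 16 5-[cis-1,4-bis(triethylsilyloxy)cyclohexyl]-4-methoxy-1-{[2-(trimethylsilyl)ethoxy]methoxy}pyridin-2(1H)-one
Conditions: SEMCl, iPr2NEt, CH2Cl2, 0 °C → rt
Reagents that add atoms: 2-(trimethylsilyl)ethoxymethyl chloride, C[Si](C)(C)CCOCCl
Why: The acidic N-hydroxy group is alkylated on oxygen by the reactive chloromethyl ether under amine base (O-alkylation of a cyclic hydroxamic acid), giving an N–O acetal that tolerates organolithium reagents and is fluoride-labile.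

Step 10
Reactants: 17 butanal; 18 N-methoxy-N-methyl-2-(triphenylphosphoranylidene)acetamide
Product: 20 (R,E)-4-(hydroxymethyl)-N-methoxy-N-methylhex-2-enamide, via (S)-2-(hydroxymethyl)butanal 19 (not isolated)
Conditions: HCHO (37% aq.), (R)-2-[diphenyl(trimethylsilyloxy)methyl]pyrrolidine (10 mol%), pH 7 buffer, toluene, rt; extract; then 18, CH2Cl2, rt
Reagents that add atoms: formaldehyde, C=O
Why: In this organocatalytic enamine α-hydroxymethylation the (R)-diarylprolinol silyl ether forms the E-enamine of butanal and blocks its Si face, so formaldehyde should add to the Re face and set the (S) centre, and the labile aldol is trapped at once by E-selective Wittig olefination with the stabilised ylide, after which the same centre is named (R) and is no longer an aldehyde α-carbon.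

Step 11
Reactants: 20 (R,E)-4-(hydroxymethyl)-N-methoxy-N-methylhex-2-enamide
Product: 21 (R,E)-4-{[(tert-butyldimethylsilyl)oxy]methyl}-N-methoxy-N-methylhex-2-enamide
Conditions: TBSCl, imidazole, DMF, rt
Reagents that add atoms: tert-butyldimethylsilyl chloride, CC(C)(C)[Si](C)(C)Cl
Why: Standard silylation of the primary alcohol masks it for the hydride, phosphonate and organolithium steps that follow.

Step 12
Reactants: 21 (R,E)-4-{[(tert-butyldimethylsilyl)oxy]methyl}-N-methoxy-N-methylhex-2-enamide
Product: 22 (R,E)-4-{[(tert-butyldimethylsilyl)oxy]methyl}hex-2-enal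
Conditions: iBu2AlH, THF, −78 °C; aqueous work-up
Reagents that add atoms: none
Why: The hydride adds once to the Weinreb amide to give a chelated hemiaminal that releases the enal only on work-up (Weinreb amide reduction), so neither over-reduction nor 1,4-reduction is expected.

Step 13
Reactants: 22 (R,E)-4-{[(tert-butyldimethylsilyl)oxy]methyl}hex-2-enal; 23 triethyl 4-phosphonocrotonate
Product: 24 ethyl (2E,4E,6E,8R)-8-{[(tert-butyldimethylsilyl)oxy]methyl}deca-2,4,6-trienoate
Conditions: LiN(SiMe3)2, THF, −78 → 0 °C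
Reagents that add atoms: none
Why: Vinylogous Horner–Wadsworth–Emmons olefination with the lithiated phosphonocrotonate should form the new C4=C5 bond E-selectively, and addition at −78 °C is faster than γ-deprotonation of the enal, so the (R) centre is kept.

Step 14
Reactants: 24 ethyl (2E,4E,6E,8R)-8-{[(tert-butyldimethylsilyl)oxy]methyl}deca-2,4,6-trienoate
Product: 25 (2E,4E,6E,8R)-8-{[(tert-butyldimethylsilyl)oxy]methyl}deca-2,4,6-trien-1-ol
Conditions: iBu2AlH, CH2Cl2, −78 °C
Reagents that add atoms: none
Why: 1,2-Reduction of the conjugated ester by the aluminium hydride gives the allylic alcohol without touching the triene or the silyl ether.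

Step 15
Reactants: 25 (2E,4E,6E,8R)-8-{[(tert-butyldimethylsilyl)oxy]methyl}deca-2,4,6-trien-1-ol
Product: 26 (2E,4E,6E,8R)-8-{[(tert-butyldimethylsilyl)oxy]methyl}deca-2,4,6-trienal
Conditions: MnO2, CH2Cl2, rt
Reagents that add atoms: none
Why: Manganese dioxide oxidises the allylic alcohol selectively to the trienal under neutral conditions (allylic oxidation), so no E/Z isomerisation or epimerisation is expected.

Step 16
Reactants: 16 5-[cis-1,4-bis(triethylsilyloxy)cyclohexyl]-4-methoxy-1-{[2-(trimethylsilyl)ethoxy]methoxy}pyridin-2(1H)-one; 26 (2E,4E,6E,8R)-8-{[(tert-butyldimethylsilyl)oxy]methyl}deca-2,4,6-trienal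
Product: 28 5-[cis-1,4-bis(triethylsilyloxy)cyclohexyl]-3-[(2E,4E,6E,8R)-8-{[(tert-butyldimethylsilyl)oxy]methyl}-1-hydroxydeca-2,4,6-trien-1-yl]-4-methoxy-1-{[2-(trimethylsilyl)ethoxy]methoxy}pyridin-2(1H)-one, via 3-lithiopyridone 27 (not isolated)
Conditions: n-BuLi, THF, −78 °C; then 26, −78 → −40 °C; aq. NH4Cl
Reagents that add atoms: none
Why: In this directed ortho-lithiation C3–H lies between the lactam carbonyl and the 4-methoxy group, both of which coordinate lithium, so it should be removed in preference to the hindered C6–H, and the aryllithium adds 1,2 to the aldehyde; the new carbinol centre forms without control and is erased in the next step.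

Step 17
Reactants: 28 the epimeric carbinols from step 16
Product: 29 5-[cis-1,4-bis(triethylsilyloxy)cyclohexyl]-3-[(2E,4E,6E,8R)-8-{[(tert-butyldimethylsilyl)oxy]methyl}deca-2,4,6-trienoyl]-4-methoxy-1-{[2-(trimethylsilyl)ethoxy]methoxy}pyridin-2(1H)-one
Conditions: Dess–Martin periodinane, pyridine, CH2Cl2, 0 °C → rt
Reagents that add atoms: none
Why: Dess–Martin oxidation of the hindered allylic carbinol under pyridine buffer should give the trienyl ketone, converging both epimers without acid that could harm the silyl ethers.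

Step 18
Reactants: 29 the 4-methoxy trienyl ketone from step 17
Product: 30 5-[cis-1,4-bis(triethylsilyloxy)cyclohexyl]-3-[(2E,4E,6E,8R)-8-{[(tert-butyldimethylsilyl)oxy]methyl}deca-2,4,6-trienoyl]-4-hydroxy-1-{[2-(trimethylsilyl)ethoxy]methoxy}pyridin-2(1H)-one
Conditions: LiOH, THF/H2O, 0 °C; then 0.5 M HCl to pH 4
Reagents that add atoms: lithium hydroxide (supplies the C4 oxygen), [Li+].[OH-]
Why: C4 is the β-carbon of both the new ketone and the lactam carbonyl, so hydroxide adds there and expels methoxide (addition–elimination hydrolysis of a vinylogous ester), and the stabilised 4-oxido anion formed shields the side chain from further base chemistry.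

Step 19
Reactants: 30 the 4-hydroxy trienyl ketone from step 18
Product: 31 3-[(2E,4E,6E,8R)-8-(hydroxymethyl)deca-2,4,6-trienoyl]-5-(cis-1,4-dihydroxycyclohexyl)-1,4-dihydroxypyridin-2(1H)-one
Conditions: Bu4NF, THF, 0 °C → rt; then 0.5 M HCl to pH 4
Reagents that add atoms: none
Why: Fluoride cleaves the three silyl ethers and triggers β-elimination of the SEM group with loss of fluorotrimethylsilane, ethene and formaldehyde (global fluoride deprotection), releasing the N-hydroxy group without touching any stereocentre.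

**Compound list**

1 | 5-bromo-2,4-dimethoxypyridine | COc1cc(OC)c(Br)cn1 | starting material
2 | 3-ethoxycyclohex-2-en-1-one | CCOC1=CC(=O)CCC1 | starting material
3 | (4,6-dimethoxypyridin-3-yl)lithium | [Li]c1cnc(OC)cc1OC | intermediate (not isolated)
4 | lithium 1-(4,6-dimethoxypyridin-3-yl)-3-ethoxycyclohex-2-en-1-olate (racemic) | CCOC1=CC([O-])(CCC1)c1cnc(OC)cc1OC.[Li+] | intermediate (not isolated)
5 | 3-(4,6-dimethoxypyridin-3-yl)cyclohex-2-en-1-one | COc1cc(OC)c(C2=CC(=O)CCC2)cn1 | intermediate
6 | lithium 5-(4,6-dimethoxypyridin-3-yl)cyclohexa-1,5-dien-1-olate | [Li+].[O-]C1=CCCC(=C1)c1cnc(OC)cc1OC | intermediate (not isolated)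
7 | 5-(4,6-dimethoxypyridin-3-yl)cyclohexa-1,5-dien-1-yl trifluoromethanesulfonate | COc1cc(OC)c(C2=CC(OS(=O)(=O)C(F)(F)F)=CCC2)cn1 | intermediate
8 | 5-(cyclohexa-1,3-dien-1-yl)-2,4-dimethoxypyridine | COc1cc(OC)c(C2=CC=CCC2)cn1 | intermediate
9 | rac-5-(2,3-dioxabicyclo[2.2.2]oct-5-en-1-yl)-2,4-dimethoxypyridine (one enantiomer drawn) | COc1cc(OC)c([C@]23OO[C@H](C=C2)CC3)cn1 | intermediate
10 | 5-(2,3-dioxabicyclo[2.2.2]octan-1-yl)-2,4-dimethoxypyridine | COc1cc(OC)c(C23CCC(CC2)OO3)cn1 | intermediate (not isolated)
11 | cis-1-(4,6-dimethoxypyridin-3-yl)cyclohexane-1,4-diol | COc1cc(OC)c([C@]2(O)CC[C@@H](O)CC2)cn1 | intermediate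
12 | 5-[cis-1,4-bis(triethylsilyloxy)cyclohexyl]-2,4-dimethoxypyridine | COc1cc(OC)c([C@]2(O[Si](CC)(CC)CC)CC[C@@H](O[Si](CC)(CC)CC)CC2)cn1 | intermediate
13 | 5-[cis-1,4-bis(triethylsilyloxy)cyclohexyl]-2,4-dimethoxypyridine 1-oxide | COc1cc(OC)c([C@]2(O[Si](CC)(CC)CC)CC[C@@H](O[Si](CC)(CC)CC)CC2)c[n+]1[O-] | intermediate
14 | 1-acetoxy-5-[cis-1,4-bis(triethylsilyloxy)cyclohexyl]-4-methoxypyridin-2(1H)-one | COc1cc(=O)n(OC(C)=O)cc1[C@]1(O[Si](CC)(CC)CC)CC[C@@H](O[Si](CC)(CC)CC)CC1 | intermediate (not isolated)
15 | 5-[cis-1,4-bis(triethylsilyloxy)cyclohexyl]-1-hydroxy-4-methoxypyridin-2(1H)-one | COc1cc(=O)n(O)cc1[C@]1(O[Si](CC)(CC)CC)CC[C@@H](O[Si](CC)(CC)CC)CC1 | intermediate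
16 | 5-[cis-1,4-bis(triethylsilyloxy)cyclohexyl]-4-methoxy-1-{[2-(trimethylsilyl)ethoxy]methoxy}pyridin-2(1H)-one | COc1cc(=O)n(OCOCC[Si](C)(C)C)cc1[C@]1(O[Si](CC)(CC)CC)CC[C@@H](O[Si](CC)(CC)CC)CC1 | intermediate
17 | butanal | CCCC=O | starting material
18 | N-methoxy-N-methyl-2-(triphenylphosphoranylidene)acetamide | CON(C)C(=O)C=P(c1ccccc1)(c1ccccc1)c1ccccc1 | starting material
19 | (S)-2-(hydroxymethyl)butanal | CC[C@H](C=O)CO | intermediate (not isolated)
20 | (R,E)-4-(hydroxymethyl)-N-methoxy-N-methylhex-2-enamide | CC[C@H](/C=C/C(=O)N(C)OC)CO | intermediate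
21 | (R,E)-4-{[(tert-butyldimethylsilyl)oxy]methyl}-N-methoxy-N-methylhex-2-enamide | CC[C@H](/C=C/C(=O)N(C)OC)CO[Si](C)(C)C(C)(C)C | intermediate
22 | (R,E)-4-{[(tert-butyldimethylsilyl)oxy]methyl}hex-2-enal | CC[C@H](/C=C/C=O)CO[Si](C)(C)C(C)(C)C | intermediate
23 | triethyl 4-phosphonocrotonate | CCOC(=O)/C=C/CP(=O)(OCC)OCC | starting material
24 | ethyl (2E,4E,6E,8R)-8-{[(tert-butyldimethylsilyl)oxy]methyl}deca-2,4,6-trienoate | CC[C@H](/C=C/C=C/C=C/C(=O)OCC)CO[Si](C)(C)C(C)(C)C | intermediate
25 | (2E,4E,6E,8R)-8-{[(tert-butyldimethylsilyl)oxy]methyl}deca-2,4,6-trien-1-ol | CC[C@H](/C=C/C=C/C=C/CO)CO[Si](C)(C)C(C)(C)C | intermediate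
26 | (2E,4E,6E,8R)-8-{[(tert-butyldimethylsilyl)oxy]methyl}deca-2,4,6-trienal | CC[C@H](/C=C/C=C/C=C/C=O)CO[Si](C)(C)C(C)(C)C | intermediate
27 | 3-lithio derivative of 16 | [Li]c1c(OC)c([C@]2(O[Si](CC)(CC)CC)CC[C@@H](O[Si](CC)(CC)CC)CC2)cn(OCOCC[Si](C)(C)C)c1=O | intermediate (not isolated)
28 | 5-[cis-1,4-bis(triethylsilyloxy)cyclohexyl]-3-[(2E,4E,6E,8R)-8-{[(tert-butyldimethylsilyl)oxy]methyl}-1-hydroxydeca-2,4,6-trien-1-yl]-4-methoxy-1-{[2-(trimethylsilyl)ethoxy]methoxy}pyridin-2(1H)-one (both carbinol epimers) | CC[C@H](/C=C/C=C/C=C/C(O)c1c(OC)c([C@]2(O[Si](CC)(CC)CC)CC[C@@H](O[Si](CC)(CC)CC)CC2)cn(OCOCC[Si](C)(C)C)c1=O)CO[Si](C)(C)C(C)(C)C | intermediate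
29 | 5-[cis-1,4-bis(triethylsilyloxy)cyclohexyl]-3-[(2E,4E,6E,8R)-8-{[(tert-butyldimethylsilyl)oxy]methyl}deca-2,4,6-trienoyl]-4-methoxy-1-{[2-(trimethylsilyl)ethoxy]methoxy}pyridin-2(1H)-one | CC[C@H](/C=C/C=C/C=C/C(=O)c1c(OC)c([C@]2(O[Si](CC)(CC)CC)CC[C@@H](O[Si](CC)(CC)CC)CC2)cn(OCOCC[Si](C)(C)C)c1=O)CO[Si](C)(C)C(C)(C)C | intermediate
30 | 5-[cis-1,4-bis(triethylsilyloxy)cyclohexyl]-3-[(2E,4E,6E,8R)-8-{[(tert-butyldimethylsilyl)oxy]methyl}deca-2,4,6-trienoyl]-4-hydroxy-1-{[2-(trimethylsilyl)ethoxy]methoxy}pyridin-2(1H)-one | CC[C@H](/C=C/C=C/C=C/C(=O)c1c(O)c([C@]2(O[Si](CC)(CC)CC)CC[C@@H](O[Si](CC)(CC)CC)CC2)cn(OCOCC[Si](C)(C)C)c1=O)CO[Si](C)(C)C(C)(C)C | intermediate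
31 | 3-[(2E,4E,6E,8R)-8-(hydroxymethyl)deca-2,4,6-trienoyl]-5-(cis-1,4-dihydroxycyclohexyl)-1,4-dihydroxypyridin-2(1H)-one | CC[C@H](/C=C/C=C/C=C/C(=O)c1c(O)c([C@]2(O)CC[C@@H](O)CC2)cn(O)c1=O)CO | target

**Step count**

Total steps: 19. Longest linear sequence: 13 steps (1 to 31 through steps 1–9 and 16–19); the side chain (steps 10–15) joins at step 16.

**Steps most likely to fail**

1. Step 4. The photooxygenation may divert into the ene reaction and dehydrogenation of the diene to the biaryl, or the benzylic endoperoxide may fragment before it is reduced. In that case the peroxide tether is abandoned. Pyridyllithium 3, made from 1 as in step 1, is added to commercial 4-[(tert-butyldimethylsilyl)oxy]cyclohexan-1-one (THF, −78 °C). Equatorial attack of the aryllithium should modestly favour cis-4-[(tert-butyldimethylsilyl)oxy]-1-(4,6-dimethoxypyridin-3-yl)cyclohexan-1-ol F1, which is separated from its trans isomer by chromatography and desilylated with Bu4NF to give 11. This sets out from 1 and rejoins the route at 11; its diastereocontrol is only moderate, which is why it is the reserve.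

2. Step 16. Deprotonation may occur at C6 instead of C3, the base may attack the N–O acetal, or metalation may be too slow for clean coupling. The carbanion is then generated by halogen–metal exchange. Compound 16 is brominated with NBS (MeCN, 0 °C) at C3, the only free nucleophilic ring position, to give 3-bromo-5-[cis-1,4-bis(triethylsilyloxy)cyclohexyl]-4-methoxy-1-{[2-(trimethylsilyl)ethoxy]methoxy}pyridin-2(1H)-one F2. Bromine–lithium exchange (n-BuLi, THF, −78 °C), which is faster than any deprotonation, regenerates 27 regiospecifically, and addition of 26 gives 28. This sets out from 16 and comes back at 28.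

3. Step 8. The acylating, HCl-releasing medium may strip the triethylsilyl ethers or ionise the tertiary benzylic C–O bond. The N–O substituent is then installed directly without acid. N-oxide 13 is O-alkylated with SEMCl (2,6-di-tert-butyl-4-methylpyridine, CH2Cl2, rt → 40 °C) to 5-[cis-1,4-bis(triethylsilyloxy)cyclohexyl]-2,4-dimethoxy-1-{[2-(trimethylsilyl)ethoxy]methoxy}pyridin-1-ium chloride F3. Its chloride removes the activated 2-O-methyl group as chloromethane and gives 16. This is the N-oxide counterpart of the Hilbert–Johnson conversion of 2-methoxypyridines into N-substituted 2-pyridones, and the same manifold as the acyl chloride reaction with an alkylating electrophile. It sets out from 13 and comes back at 16, bypassing 14 and 15.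

**Further compounds**

F1 | step 4 | cis-4-[(tert-butyldimethylsilyl)oxy]-1-(4,6-dimethoxypyridin-3-yl)cyclohexan-1-ol | COc1cc(OC)c([C@]2(O)CC[C@@H](O[Si](C)(C)C(C)(C)C)CC2)cn1
F2 | step 16 | 3-bromo-5-[cis-1,4-bis(triethylsilyloxy)cyclohexyl]-4-methoxy-1-{[2-(trimethylsilyl)ethoxy]methoxy}pyridin-2(1H)-one | COc1c(Br)c(=O)n(OCOCC[Si](C)(C)C)cc1[C@]1(O[Si](CC)(CC)CC)CC[C@@H](O[Si](CC)(CC)CC)CC1
F3 | step 8 | 5-[cis-1,4-bis(triethylsilyloxy)cyclohexyl]-2,4-dimethoxy-1-{[2-(trimethylsilyl)ethoxy]methoxy}pyridin-1-ium chloride | COc1cc(OC)c([C@]2(O[Si](CC)(CC)CC)CC[C@@H](O[Si](CC)(CC)CC)CC2)c[n+]1OCOCC[Si](C)(C)C.[Cl-]
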